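**Retrosynthetic overview**

1. Locants: dienone ring C1 (C=O), C2 (allyl), C3, C4 (quaternary, OMe), C5 (OMe), C6; Cα is the side-chain methine. The target comes from its aryl silyl ether, and that from closure of the C1–C2 bond.
2. Enabling feature: the atoms O–C4–C5(OMe)=C6–C1(=O) of the dienone are, atom for atom, a 4-methoxyfuran-2(5H)-one (methyl tetronate) ring. A (Z)-vinyllithium at C2, carried on C4, takes the lactone carbonyl C1 from the ring oxygen, so the furanone becomes the cyclohexa-2,5-dienone and the freed C4 alkoxide is methylated in the same flask.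
3. The tetronate comes from a tertiary α-hydroxy methyl ester and Ph3P=C=C=O (ester carbon = C5, ester OMe = the C5 methoxy, ylide carbons = C6 and C1). The (Z)-C2–I bond comes from the alkyne by trans-hydrosilylation and iododesilylation.
4. C4 and Cα are set together by one catalytic asymmetric Mukaiyama aldol between an alkynyl α-keto ester (pent-1-en-4-yne + dimethyl oxalate) and the enol silane of silyl-protected 4'-hydroxy-3'-methoxypropiophenone; the aryl ketone is then reduced to the benzylic CH2.
5. Ring order: the arene is bought; the furanone is closed in step 8; the carbocycle is made from the furanone in step 9.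

Key step: step 9

Assumption (chemistry): the Cu(OTf)2/(S,S)-t-Bu-box aldol of step 4 is taken to follow the sense known for pyruvate esters (Si-face attack on the chelated keto ester, syn adduct); if the opposite sense were found, the (R,R)-ligand would be used.

**Route**

Step 1
Reactants: 1 1-(4-hydroxy-3-methoxyphenyl)propan-1-one
Product: 2 1-[3-methoxy-4-(triisopropylsilyloxy)phenyl]propan-1-one
Conditions: i-Pr3SiCl, imidazole, DMF, rt
Reagents that add atoms: chlorotri(propan-2-yl)silane, CC(C)[Si](Cl)(C(C)C)C(C)C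
Why: Imidazole-promoted silylation of the phenol gives a triisopropylsilyl ether that should tolerate the organolithium, Lewis acid and protic acid steps that follow.

Step 2
Reactants: 2 1-[3-methoxy-4-(triisopropylsilyloxy)phenyl]propan-1-one
Product: 3 trimethyl{[(1Z)-1-[3-methoxy-4-(triisopropylsilyloxy)phenyl]prop-1-en-1-yl]oxy}silane
Conditions: Me3SiOTf, Et3N, CH2Cl2, 0 °C
Reagents that add atoms: trimethylsilyl trifluoromethanesulfonate, C[Si](C)(C)OS(=O)(=O)C(F)(F)F
Why: Soft enolisation of the aryl ethyl ketone (silyl enol ether formation) should give mainly the (Z)-enol silane, and the geometry is not critical because the aldol of step 4 is stereoconvergent.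

Step 3
Reactants: 4 pent-1-en-4-yne; 5 dimethyl oxalate
Product: 7 methyl 2-oxohept-6-en-3-ynoate, via lithium acetylide 6 (not isolated)
Conditions: n-BuLi, THF, −78 °C; then added to 5 (3 equiv), THF, −78 °C; aq. NH4Cl
Reagents that add atoms: none
Why: Inverse addition of the lithium acetylide to excess dimethyl oxalate at low temperature should stop at mono-acylation and give the alkynyl α-keto ester (C-acylation of an acetylide by an oxalate diester).

Step 4
Reactants: 3 trimethyl{[(1Z)-1-[3-methoxy-4-(triisopropylsilyloxy)phenyl]prop-1-en-1-yl]oxy}silane; 7 methyl 2-oxohept-6-en-3-ynoate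
Product: 9 methyl (2R,3S)-2-hydroxy-4-[3-methoxy-4-(triisopropylsilyloxy)phenyl]-3-methyl-4-oxo-2-(pent-4-en-1-yn-1-yl)butanoate, via O-trimethylsilyl ether 8 (not isolated)
Conditions: Cu(OTf)2 (10 mol%), 2,2'-(propane-2,2-diyl)bis[(4S)-4-tert-butyl-4,5-dihydro-1,3-oxazole] (11 mol%), THF, −78 °C; then 1 M HCl, THF, 0 °C
Reagents that add atoms: none
Why: Catalytic asymmetric Mukaiyama aldol addition to an α-keto ester: the keto ester chelates divalent copper through both carbonyl oxygens, the tert-butyl groups of the ligand leave the Si face of the ketone open and the open transition state gives the syn adduct, so C2 (R, the later C4) and C3 (S, the later Cα) are set together under catalyst control, and mild acid then removes the transferred trimethylsilyl group.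

Step 5
Reactants: 9 methyl (2R,3S)-2-hydroxy-4-[3-methoxy-4-(triisopropylsilyloxy)phenyl]-3-methyl-4-oxo-2-(pent-4-en-1-yn-1-yl)butanoate
Product: 10 methyl (2R,3R)-2-hydroxy-4-[3-methoxy-4-(triisopropylsilyloxy)phenyl]-3-methyl-2-(pent-4-en-1-yn-1-yl)butanoate
Conditions: Et3SiH (4 equiv), CF3CO2H, CH2Cl2, 0 °C to rt
Reagents that add atoms: none
Why: Ionic hydrogenation should take the electron-rich aryl ketone to the methylene by hydride transfer to the protonated carbonyl and then to the para-silyloxy-stabilised benzylic cation, while alkyne, alkene, ester and tertiary alcohol are left alone; no stereocentre is touched, and the descriptor at C3 changes from S to R only because the priority of C4 falls.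

Step 6
Reactants: 10 methyl (2R,3R)-2-hydroxy-4-[3-methoxy-4-(triisopropylsilyloxy)phenyl]-3-methyl-2-(pent-4-en-1-yn-1-yl)butanoate
Product: 11 methyl (2R,3R)-2-hydroxy-4-[3-methoxy-4-(triisopropylsilyloxy)phenyl]-3-methyl-2-[(1Z)-2-(triethylsilyl)penta-1,4-dien-1-yl]butanoate
Conditions: [Cp*Ru(MeCN)3]PF6 (2 mol%), Et3SiH, CH2Cl2, 0 °C to rt
Reagents that add atoms: triethylsilane, CC[SiH](CC)CC
Why: Ruthenium-catalysed trans-hydrosilylation of the internal alkyne adds H and Si anti and should place silicon on the alkyne carbon remote from the propargylic hydroxyl and the quaternary centre, which gives the (Z)-vinylsilane with silicon cis to the carbinol carbon and leaves the terminal alkene alone.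

Step 7
Reactants: 11 methyl (2R,3R)-2-hydroxy-4-[3-methoxy-4-(triisopropylsilyloxy)phenyl]-3-methyl-2-[(1Z)-2-(triethylsilyl)penta-1,4-dien-1-yl]butanoate
Product: 12 methyl (2R,3R)-2-hydroxy-2-[(1Z)-2-iodopenta-1,4-dien-1-yl]-4-[3-methoxy-4-(triisopropylsilyloxy)phenyl]-3-methylbutanoate
Conditions: NIS (1.2 equiv), 2,6-lutidine, MeCN/ClCH2CN (4:1), 0 °C, dark
Reagents that add atoms: N-iodosuccinimide, O=C1CCC(=O)N1I
Why: Electrophilic ipso-iododesilylation of the vinylsilane (β-silyl cation, loss of silicon) should proceed with retention to the (Z)-vinyl iodide, and acid-free NIS in acetonitrile is chosen so that the electron-rich arene is not iodinated.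

Step 8
Reactants: 12 methyl (2R,3R)-2-hydroxy-2-[(1Z)-2-iodopenta-1,4-dien-1-yl]-4-[3-methoxy-4-(triisopropylsilyloxy)phenyl]-3-methylbutanoate; 13 (triphenylphosphoranylidene)ketene
Product: 15 (5R)-5-[(1Z)-2-iodopenta-1,4-dien-1-yl]-4-methoxy-5-[(2R)-1-[3-methoxy-4-(triisopropylsilyloxy)phenyl]propan-2-yl]furan-2(5H)-one, via acyloxy phosphorus ylide 14 (not isolated)
Conditions: 13 (1.3 equiv), PhCO2H (cat.), toluene, 110 °C
Reagents that add atoms: none
Why: Tetronate synthesis by addition of the tertiary alcohol to the ketene of 13 and intramolecular Wittig olefination of the neighbouring methyl ester carbonyl by the resulting stabilised ylide closes the 4-methoxyfuran-2(5H)-one, the ester methoxy becoming the enol ether methoxy, with no stereocentre involved.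

Step 9
Reactants: 15 (5R)-5-[(1Z)-2-iodopenta-1,4-dien-1-yl]-4-methoxy-5-[(2R)-1-[3-methoxy-4-(triisopropylsilyloxy)phenyl]propan-2-yl]furan-2(5H)-one
Product: 19 (4R)-4,5-dimethoxy-4-[(2R)-1-[3-methoxy-4-(triisopropylsilyloxy)phenyl]propan-2-yl]-2-(prop-2-en-1-yl)cyclohexa-2,5-dien-1-one, via vinyllithium 16 (not isolated), via bridged lithium alkoxide 17 (not isolated), via lithium dienone alkoxide 18 (not isolated)
Conditions: t-BuLi (2.1 equiv), Et2O, −78 to −40 °C; then MeOTf (1.5 equiv), −78 to 0 °C
Reagents that add atoms: methyl trifluoromethanesulfonate, COS(=O)(=O)C(F)(F)F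
Why: Proposed new method: iodine–lithium exchange, which is faster than attack of tert-butyllithium on the lactone at −78 °C, gives vinyllithium 16, whose carbanion carbon C2 is held cis to C4 and lies over the lactone carbonyl C1; it adds to C1 (6-exo-trig for the new carbocycle, 5-exo-trig for the transient dihydrofuranolate ring) to give the bridged 7-oxanorbornadiene-type alkoxide 17, which should collapse at once by breaking the C1–O7 bond because this releases the strain of the bicycle and forms a cross-conjugated vinylogous ester. The closest known reaction types are the Parham cyclisation of aryl- and vinyllithiums onto esters and the anionic 1,4 O-to-C acyl shift of (Z)-γ-lithioallyl esters (the vinylogous relative of the anionic Fries rearrangement); what is new is that the migrating acyl group is the lactone carbonyl of a tetronate, so that the furanone ring is turned into the cyclohexa-2,5-dienone. No new stereocentre is formed: the C4–O bond is never broken, so C4 (R) and Cα (R) are carried over unchanged, and the bridgehead C1 of 17 is fixed by the bicycle and lost on opening. The step needs exchange before carbonyl addition, which the iodide, the low temperature and the second equivalent of tert-butyllithium (it destroys tert-butyl iodide) should secure, and attack at C1 only, which the Z geometry from steps 6 and 7 secures because C5 could be reached only through a four-membered ring. The tertiary lithium alkoxide 18 is then O-methylated by methyl triflate in the same flask, which installs the C4 methoxy group and stops the alkoxide from returning to C1.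

Step 10
Reactants: 19 (4R)-4,5-dimethoxy-4-[(2R)-1-[3-methoxy-4-(triisopropylsilyloxy)phenyl]propan-2-yl]-2-(prop-2-en-1-yl)cyclohexa-2,5-dien-1-one
Product: 20 (4R)-4-[(2R)-1-(4-hydroxy-3-methoxyphenyl)propan-2-yl]-4,5-dimethoxy-2-(prop-2-en-1-yl)cyclohexa-2,5-dien-1-one
Conditions: n-Bu4NF, AcOH, THF, 0 °C
Reagents that add atoms: none
Why: Fluoride-induced cleavage of the aryl silyl ether (Si–F bond formation) should free the phenol, with acetic acid buffering the phenoxide so that the dienone and the enol ether are not exposed to base.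

**Compound list**

1 | 1-(4-hydroxy-3-methoxyphenyl)propan-1-one | CCC(=O)c1ccc(O)c(OC)c1 | starting material
2 | 1-[3-methoxy-4-(triisopropylsilyloxy)phenyl]propan-1-one | CCC(=O)c1ccc(O[Si](C(C)C)(C(C)C)C(C)C)c(OC)c1 | intermediate
3 | trimethyl{[(1Z)-1-[3-methoxy-4-(triisopropylsilyloxy)phenyl]prop-1-en-1-yl]oxy}silane | C/C=C(\O[Si](C)(C)C)c1ccc(O[Si](C(C)C)(C(C)C)C(C)C)c(OC)c1 | intermediate
4 | pent-1-en-4-yne | C=CCC#C | starting material
5 | dimethyl oxalate | COC(=O)C(=O)OC | starting material
6 | (pent-4-en-1-yn-1-yl)lithium | [Li]C#CCC=C | intermediate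
7 | methyl 2-oxohept-6-en-3-ynoate | C=CCC#CC(=O)C(=O)OC | intermediate
8 | methyl (2R,3S)-4-[3-methoxy-4-(triisopropylsilyloxy)phenyl]-3-methyl-4-oxo-2-(pent-4-en-1-yn-1-yl)-2-(trimethylsilyloxy)butanoate | C=CCC#C[C@](O[Si](C)(C)C)([C@H](C)C(=O)c1ccc(O[Si](C(C)C)(C(C)C)C(C)C)c(OC)c1)C(=O)OC | intermediate
9 | methyl (2R,3S)-2-hydroxy-4-[3-methoxy-4-(triisopropylsilyloxy)phenyl]-3-methyl-4-oxo-2-(pent-4-en-1-yn-1-yl)butanoate | C=CCC#C[C@](O)([C@H](C)C(=O)c1ccc(O[Si](C(C)C)(C(C)C)C(C)C)c(OC)c1)C(=O)OC | intermediate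
10 | methyl (2R,3R)-2-hydroxy-4-[3-methoxy-4-(triisopropylsilyloxy)phenyl]-3-methyl-2-(pent-4-en-1-yn-1-yl)butanoate | C=CCC#C[C@](O)([C@H](C)Cc1ccc(O[Si](C(C)C)(C(C)C)C(C)C)c(OC)c1)C(=O)OC | intermediate
11 | methyl (2R,3R)-2-hydroxy-4-[3-methoxy-4-(triisopropylsilyloxy)phenyl]-3-methyl-2-[(1Z)-2-(triethylsilyl)penta-1,4-dien-1-yl]butanoate | C=CC/C([Si](CC)(CC)CC)=C/[C@](O)([C@H](C)Cc1ccc(O[Si](C(C)C)(C(C)C)C(C)C)c(OC)c1)C(=O)OC | intermediate
12 | methyl (2R,3R)-2-hydroxy-2-[(1Z)-2-iodopenta-1,4-dien-1-yl]-4-[3-methoxy-4-(triisopropylsilyloxy)phenyl]-3-methylbutanoate | C=CC/C(I)=C/[C@](O)([C@H](C)Cc1ccc(O[Si](C(C)C)(C(C)C)C(C)C)c(OC)c1)C(=O)OC | intermediate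
13 | (triphenylphosphoranylidene)ketene | O=C=C=P(c1ccccc1)(c1ccccc1)c1ccccc1 | starting material
14 | methyl (2R,3R)-2-[(1Z)-2-iodopenta-1,4-dien-1-yl]-4-[3-methoxy-4-(triisopropylsilyloxy)phenyl]-3-methyl-2-{[(triphenyl-λ5-phosphanylidene)acetyl]oxy}butanoate | C=CC/C(I)=C/[C@](OC(=O)C=P(c1ccccc1)(c1ccccc1)c1ccccc1)([C@H](C)Cc1ccc(O[Si](C(C)C)(C(C)C)C(C)C)c(OC)c1)C(=O)OC | intermediate
15 | (5R)-5-[(1Z)-2-iodopenta-1,4-dien-1-yl]-4-methoxy-5-[(2R)-1-[3-methoxy-4-(triisopropylsilyloxy)phenyl]propan-2-yl]furan-2(5H)-one | C=CC/C(I)=C/[C@]1(OC(=O)C=C1OC)[C@H](C)Cc2ccc(O[Si](C(C)C)(C(C)C)C(C)C)c(OC)c2 | intermediate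
16 | [(1E)-1-{(2R)-3-methoxy-5-oxo-2-[(2R)-1-[3-methoxy-4-(triisopropylsilyloxy)phenyl]propan-2-yl]-2,5-dihydrofuran-2-yl}penta-1,4-dien-2-yl]lithium (lithium in the place of the iodine of 15, cis to the furanone carbon; E only because carbon outranks lithium) | C=CC/C([Li])=C/[C@]1(OC(=O)C=C1OC)[C@H](C)Cc2ccc(O[Si](C(C)C)(C(C)C)C(C)C)c(OC)c2 | intermediate
17 | lithium 5-methoxy-4-[(2R)-1-[3-methoxy-4-(triisopropylsilyloxy)phenyl]propan-2-yl]-2-(prop-2-en-1-yl)-7-oxabicyclo[2.2.1]hepta-2,5-dien-1-olate (C4 as in 15; bridgehead C1 fixed by the bicycle) | C=CCC1=C[C@]2(O[C@]1(O[Li])C=C2OC)[C@H](C)Cc3ccc(O[Si](C(C)C)(C(C)C)C(C)C)c(OC)c3 | intermediate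
18 | lithium (1R)-2-methoxy-1-[(2R)-1-[3-methoxy-4-(triisopropylsilyloxy)phenyl]propan-2-yl]-4-oxo-5-(prop-2-en-1-yl)cyclohexa-2,5-dien-1-olate | C=CCC1=C[C@](O[Li])([C@H](C)Cc2ccc(O[Si](C(C)C)(C(C)C)C(C)C)c(OC)c2)C(OC)=CC1=O | intermediate
19 | (4R)-4,5-dimethoxy-4-[(2R)-1-[3-methoxy-4-(triisopropylsilyloxy)phenyl]propan-2-yl]-2-(prop-2-en-1-yl)cyclohexa-2,5-dien-1-one | C=CCC1=C[C@](OC)([C@H](C)Cc2ccc(O[Si](C(C)C)(C(C)C)C(C)C)c(OC)c2)C(OC)=CC1=O | intermediate
20 | (4R)-4-[(2R)-1-(4-hydroxy-3-methoxyphenyl)propan-2-yl]-4,5-dimethoxy-2-(prop-2-en-1-yl)cyclohexa-2,5-dien-1-one | C=CCC1=C[C@](OC)([C@H](C)Cc2ccc(O)c(OC)c2)C(OC)=CC1=O | target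

**Step count and risks**

Total step count: 10. Longest linear sequence: 9 steps (from 1 through steps 1, 2, 4, 5, 6, 7, 8, 9 and 10).

Steps most likely to fail:

Step 9. The vinyllithium may fail to add across the furanone because the bridged adduct is strained, and then be protonated or attack a second molecule; the hindered tertiary alkoxide may also be methylated too slowly. The fallback uses known chemistry, sets out from 15 and comes back at 19. Half-reduction of the lactone with i-Bu2AlH (CH2Cl2, −78 °C) should give the lactol (5R)-5-[(1Z)-2-iodopenta-1,4-dien-1-yl]-4-methoxy-5-[(2R)-1-[3-methoxy-4-(triisopropylsilyloxy)phenyl]propan-2-yl]-2,5-dihydrofuran-2-ol F1 as both anomers. Its open γ-hydroxy enal form should undergo an intramolecular Nozaki–Hiyama–Kishi reaction (CrCl2, NiCl2 cat., DMSO, rt), in which the vinylchromium at C2 adds to the aldehyde C1. This is an unstrained six-membered closure of the same C1–C2 bond and should give (1R)-2-methoxy-1-[(2R)-1-[3-methoxy-4-(triisopropylsilyloxy)phenyl]propan-2-yl]-5-(prop-2-en-1-yl)cyclohexa-2,5-diene-1,4-diol F2 as both carbinol epimers. MnO2 (CH2Cl2) should oxidise the doubly allylic secondary alcohol to the quinol (4R)-4-hydroxy-5-methoxy-4-[(2R)-1-[3-methoxy-4-(triisopropylsilyloxy)phenyl]propan-2-yl]-2-(prop-2-en-1-yl)cyclohexa-2,5-dien-1-one F3, and MeI/Ag2O should methylate the tertiary alcohol to 19.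

Step 4. Facial or syn selectivity may be eroded with a ketone-derived enol silane, or the enol silane may add in a conjugate sense to the alkynyl ketone. The fallback sets out from 7 and comes back at 8, which is hydrolysed to 9 as in step 4. The nucleophile is changed to the thioester silyl ketene acetal [1-(ethylsulfanyl)prop-1-en-1-yl]oxy(trimethyl)silane F4 (from S-ethyl propanethioate, LiN(i-Pr)2, Me3SiCl, THF, −78 °C; either geometry), the nucleophile class for which this copper-catalysed aldol is best established. Under the same catalyst it should give methyl (2R,3S)-4-(ethylsulfanyl)-3-methyl-4-oxo-2-(pent-4-en-1-yn-1-yl)-2-(trimethylsilyloxy)butanoate F5. The aryl group is then brought in by Fukuyama coupling (PdCl2(PPh3)2 cat., THF/toluene, rt) of this thioester with [3-methoxy-4-(triisopropylsilyloxy)phenyl]zinc iodide F7. F7 is made by zinc insertion (Zn, LiCl, THF) into (4-iodo-2-methoxyphenoxy)tri(propan-2-yl)silane F6, itself from 4-iodo-2-methoxyphenol and i-Pr3SiCl.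

Step 5. The benzylic cation may lose a proton to a styrene and be re-reduced, which would epimerise Cα, or it may be captured by the neighbouring ester, leading to lactonisation. The fallback sets out from 9 and comes back at 10. Condensation with 4-methylbenzenesulfonohydrazide (EtOH, 60 °C) should give the tosylhydrazone methyl (2R,3R)-2-hydroxy-4-[3-methoxy-4-(triisopropylsilyloxy)phenyl]-3-methyl-4-[2-(4-methylbenzenesulfonyl)hydrazinylidene]-2-(pent-4-en-1-yn-1-yl)butanoate F8. Reduction with catecholborane (CHCl3, 0 °C) and decomposition with NaOAc·3H2O (reflux) should then give the methylene through a diazene, with no cationic centre next to the stereocentre.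

Further compounds
F1 | step 9 | (5R)-5-[(1Z)-2-iodopenta-1,4-dien-1-yl]-4-methoxy-5-[(2R)-1-[3-methoxy-4-(triisopropylsilyloxy)phenyl]propan-2-yl]-2,5-dihydrofuran-2-ol (both anomers) | C=CC/C(I)=C/[C@]1(OC(O)C=C1OC)[C@H](C)Cc2ccc(O[Si](C(C)C)(C(C)C)C(C)C)c(OC)c2
F2 | step 9 | (1R)-2-methoxy-1-[(2R)-1-[3-methoxy-4-(triisopropylsilyloxy)phenyl]propan-2-yl]-5-(prop-2-en-1-yl)cyclohexa-2,5-diene-1,4-diol (both C4 epimers) | C=CCC1=C[C@](O)([C@H](C)Cc2ccc(O[Si](C(C)C)(C(C)C)C(C)C)c(OC)c2)C(OC)=CC1O
F3 | step 9 | (4R)-4-hydroxy-5-methoxy-4-[(2R)-1-[3-methoxy-4-(triisopropylsilyloxy)phenyl]propan-2-yl]-2-(prop-2-en-1-yl)cyclohexa-2,5-dien-1-one | C=CCC1=C[C@](O)([C@H](C)Cc2ccc(O[Si](C(C)C)(C(C)C)C(C)C)c(OC)c2)C(OC)=CC1=O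
F4 | step 4 | [1-(ethylsulfanyl)prop-1-en-1-yl]oxy(trimethyl)silane (either geometry) | CC=C(SCC)O[Si](C)(C)C
F5 | step 4 | methyl (2R,3S)-4-(ethylsulfanyl)-3-methyl-4-oxo-2-(pent-4-en-1-yn-1-yl)-2-(trimethylsilyloxy)butanoate | C=CCC#C[C@](O[Si](C)(C)C)([C@H](C)C(=O)SCC)C(=O)OC
F6 | step 4 | (4-iodo-2-methoxyphenoxy)tri(propan-2-yl)silane | COc1cc(I)ccc1O[Si](C(C)C)(C(C)C)C(C)C
F7 | step 4 | [3-methoxy-4-(triisopropylsilyloxy)phenyl]zinc iodide | COc1cc([Zn]I)ccc1O[Si](C(C)C)(C(C)C)C(C)C
F8 | step 5 | methyl (2R,3R)-2-hydroxy-4-[3-methoxy-4-(triisopropylsilyloxy)phenyl]-3-methyl-4-[2-(4-methylbenzenesulfonyl)hydrazinylidene]-2-(pent-4-en-1-yn-1-yl)butanoate | C=CCC#C[C@](O)([C@H](C)C(=NNS(=O)(=O)c1ccc(C)cc1)c1ccc(O[Si](C(C)C)(C(C)C)C(C)C)c(OC)c1)C(=O)OC
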